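If two molecules of starting material must meet to make one target, the rate goes with the square of the concentration, which is called second-order, and the reciprocal of the concentration then climbs in a straight line with time, at a slope κ. Here is what we have and what is asked.

| setting | green | ochre | oak | ash | maple | alder | birch |
|---|---|---|---|---|---|---|---|
| starting material | 0.78 M | 1.4 M | 0.80 M | 1.0 M | 3.0 M | 2.0 M | 1.5 M |
| remark | run made earlier | run made earlier |  |  |  |  |  |
| time |  |  | 10 min | 10 min | 10 min | 10 min | 10 min |

| run | time / min | target / % |
|---|---|---|
| green | 1.33 | 31.5 |
| green | 4.00 | 57.8 |
| green | 6.00 | 66.0 |
| green | 10.0 | 76.8 |
| ochre | 1.33 | 45.0 |
| ochre | 4.00 | 70.6 |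
| ochre | 6.00 | 78.0 |
| ochre | 10.0 | 84.2 |

(each reading ± 0.5 percentage points)

- a species is counted by the starting material in it: one target counts as two

- the flasks put in order of amount of target, in percent of the starting material charged, best first, at 10 min (oak / ash / maple / alder / birch)
- the amount of target, in percent of the starting material charged of the flask you put first, at 10 min
- the amount of target, in percent of the starting material charged of the flask you put last, at 10 min

Call the charge C and the time t, and write n = κCt, the meeting number (the field's Damköhler number). Follow one molecule of starting material: its chance of being still unmet is 1/(1+n), and its chance of having gone to target is y = n/(1+n). So y/(1−y) read from a run equals n, and dividing by Ct gives κ.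

The first green reading gives 0.443 M⁻¹ min⁻¹; this κ, the slope of the reciprocal concentration, is what we carry. The first ochre reading, at a different charge, gives 0.439 M⁻¹ min⁻¹, the same within scatter.

There is a second fork. At 10.0 min the rule promises 77.6% for green and 86.1% for ochre, but the readings are 76.8% and 84.2%. We take these gaps as target leaving by a further step, which is our assumption, since target readings alone can't name the cause. On average over the two runs, a target molecule still stands at 10.0 min with chance K = 98.4%, a reading resting on these two gaps, with each reading good to 0.5 percentage points.

At equal time n follows the charge, so our order follows it too: maple has the largest charge and oak the smallest. Maple has n = 13.3, so Ky gives 91.5%. Oak has n = 3.55, which gives 76.7%.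

The forecast puts maple > alder > birch > ash > oak, on the ground that “The loss is small, so the order should stay the same”, and it gives 89% for maple, lower than our figure, and 77.3% for oak.

The flasks give maple > alder > birch > ash > oak, with 91.3% in maple and 76.7% in oak.

    target → over-reaction product (k = 0.00210 min⁻¹)
    2 starting material → target (k = 0.220 M⁻¹ min⁻¹)

The way out of target is the step to over-reaction product, and the half-life of target by that step alone in maple is 5.5 h, much longer than 10 min; maple holds 1.66% of that product at 10.0 min. Now take the neighbour of maple, charged with 1.2 M in place of 3.0 M, at the same time. Its meeting number is 5.32, so the chance of a molecule staying unmet is 15.8%, and with K the target comes to 82.8%. That flask holds 82.7% of target, with 16% of starting material left.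

The runs come from a simulation with constants of no real substance, and the scatter is random.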